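**Remark (conventions and one assumption):** core locants C1–C9 and the descriptors attached to them follow the definition under "Structural features", and "exo" on ring B means the face turned away from C1. It is assumed that one of the two pseudoenantiomeric cinchona thioureas selects the carbonyl arm leading to 14; which of them does so is to be established on the first run.

## Structural features

The target is a bicyclo[3.3.1]nonane carbocycle. Ring A (C1, C2, C3, C4, C5, C9) and ring B (C3, C4, C5, C6, C7, C8) share the unit C3–C4–C5, the C4 ketone is the one-carbon bridge, and the nitrogen on C1 carries an (E)-7-oxododec-2-enoyl chain (C1'–C12').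

Seven contiguous stereocentres sit on the nine ring carbons:
- C3, the bridgehead tertiary carbinol, and C5, the bridgehead CH;
- C1, with nitrogen exo (equatorial on ring A);
- C9, whose hydroxyl is cis to that nitrogen, axial on ring A and syn to the C4 carbonyl;
- C6, whose hydroxyl is axial on ring B;
- C7–C8, an epoxide on the same convex (exo) face of ring B as the C6 hydroxyl.

The fragile groups are the two β-ketols C9(OH)–C5–C4=O and C6(OH)–C5–C4=O (retro-aldol), the α-ketol C3(OH)–C4=O (acyloin shift), the epoxide between the C3 and C6 oxygens (acid, nucleophiles), and in the chain the acrylamide acceptor and the C7' ketone.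

The real difficulty is the packing of five oxygen functions and one nitrogen on a nine-carbon cage with an oxygenated quaternary bridgehead, together with the absolute configuration of a core that has no obvious chiral-pool origin.

The feature exploited is that ring A is a three-carbon strap C2–C1–C9 laid across C3 and C5, the two α-carbons of the C4 ketone of ring B, while C3 is also α to C8. If C8 is carried as a second carbonyl, ring B becomes a mirror-symmetric 2-alkoxycyclohexane-1,3-dione and the strap a 2-amidoacrolein. One annulation can then form C2–C3 and C5–C9, close ring A and set C1, C3, C5 and C9.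

## Logic of the disconnections

**23 ⇒ 22 ⇒ 21 + 12.** The C9 O–Si bond and the amide N–C(=O) bond are cut first. The chain holds a ketone that would not survive hydrazine and an alkene that would not survive hydrogenolysis, so it must arrive last. The cut removes twelve carbons and all chain functionality from the core problem. The forward steps must acylate nitrogen in the presence of two free hydroxyls and remove the silyl group without harming the epoxide or the ketols.

**12 ⇒ 10 + 11; 10 ⇒ 8 + 9.** The C2'=C3' bond is cut as a cross-metathesis and the C6'–C7' bond as a ketone synthesis from an acid chloride. Both cuts end at catalogue compounds within two steps. The forward steps need E selectivity and mono-addition of the organomagnesium reagent.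

**21 ⇒ 20.** The N–C bond of the benzyl carbamate and the O–CH2Ph bond at C3 are cut together. With both heteroatoms under hydrogenolysable groups, one neutral operation frees them and no acid meets the epoxide. The 2-oxygenated 1,3-dicarbonyl array also never carries a free hydroxyl while both carbonyls are present. The forward step must cleave a hindered tertiary benzyl ether and leave the epoxide alone.

**20 ⇒ 19.** The C7–O and C8–O bonds of the epoxide are cut to the C7=C8 alkene. The exo C6 hydroxyl can steer the oxidant to its own face, which is also the open one, so two stereocentres are removed at little risk. The forward step needs syn delivery.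

**19 ⇒ 17 ⇒ 16.** The allylic alcohol is traced to the α,β-epoxy ketone by reversing a 1,3-transposition (C6–O kept, C8=O restored), and the epoxide to the C6=C7 enone. This returns C8 to the carbonyl level that the annulation needs and turns the C6 stereocentre into a face-selective addition on a cage. The peroxide must add to C6 from the exo face without cleaving the non-enolisable 1,3-diketone, and hydrazine must condense at C8 and not at C4.

**16 ⇒ 15 ⇒ 14.** The C6=C7 bond is cut back to the saturated ketone through the silyl enol ether, and the C9 O–Si bond is cut. Only C8 can enolise, because C4 lies between the quaternary C3 and the bridgehead C5, so regiochemistry is not an issue. One silylation both arms the ketone and caps the C9 hydroxyl, which closes the retro-aldol path for the basic steps. The forward demand is dehydrogenation of a hindered silyl enol ether.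

**14 ⇒ 4 + 7.** C2–C3 and C5–C9 are cut, ring A is opened and four stereocentres are cleared, leaving two achiral partners; this is the largest simplification in the plan. The forward annulation must choose one of two carbonyl arms, place nitrogen exo and place the C9 hydroxyl syn to C4=O. The nitrogen is carried as a benzyl carbamate and not as a tert-butyl carbamate, because the latter is cleaved by silyl triflates and would need acid beside the epoxide at the end. The closure is of the enolendo type.

**4 ⇒ 2 + 3; 2 ⇒ 1.** The C3–O bond is cut as a carbenoid O–H insertion and the diazo group as a diazo transfer. Insertion must outrun Wolff ring contraction.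

**7 ⇒ 6 ⇒ 5.** The C1=C2 methylene bond is cut as a Mannich-type condensation with formaldehyde, and the aldehyde is traced to the alcohol. The product is an electron-poor enamide prone to polymerisation, so it is made last and used at once.

## Other disconnections considered

**Alternative 1:** The cut is the C1–N bond, with nitrogen delivered late from a carbamate on the C9 oxygen.
- Forward key step: the primary carbamate A2 (C1 still a methylene, tert-butyldimethylsilyl ethers on C3 and C6, epoxide in place) would be oxidised with PhI(OAc)2 and MgO in the presence of Rh2(OAc)4 (dirhodium tetraacetate, divalent rhodium). The rhodium nitrenoid would insert into the exo C1–H bond and give the cis-fused oxazolidinone A1.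
- In its favour: insertion proceeds with retention and the five-membered tether reaches only the C1 hydrogen cis to the C9 oxygen. The C1/C9 relationship is therefore fixed by geometry, which is better than the chosen plan, where it rests on equilibration. The cage of A2 would need only propenal A3 as three-carbon partner, for which the base-mediated annulation is established; on precedent for the acceptor the alternative is also better.
- Against it here: an unactivated secondary C–H is the least reactive class for carbamate nitrenoids. A2 offers competitors: the tertiary C5–H (also a five-membered closure, though deactivated by the C4 carbonyl) and the C6–H activated by its silyloxy group (six-membered closure). The tertiary bridgehead hydroxyl would have to be silylated, and the oxazolidinone must afterwards be opened in a molecule with two β-ketols and an epoxide.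
- Comparison: on structure both plans build the same cage and face the same question of absolute configuration, since an annulation with A3 needs the same carbonyl-arm selection. On mechanism the alternative is more stereospecific at C1 but less predictable in site selectivity. On step economy it is worse by three to four operations (carbamoylation, insertion, ring opening) for a nitrogen that the chosen plan brings in with the acceptor.

**Alternative 2:** The cut is the C3–C4 bond.
- Forward key step: the precursor A5 is a (Z)-cyclooctenone (C3 ketone conjugated with C7=C8) with the formyl carbon C4 on C5, silyl ethers on C6 and C9 and a tert-butyl carbamate on C1. A triazolium-derived carbene would turn the formyl group into an acyl anion equivalent that attacks the C3 ketone across the ring and gives the bridgehead ketol A4, closing rings A and B at once.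
- In its favour: the tertiary α-ketol C3(OH)–C4=O appears directly at the right oxidation level and the bridge can only form cis. C6–O and C7=C8 are already present, so about four steps would follow the key step against eight in the chosen plan; on this count the alternative is clearly better. Intramolecular aldehyde–ketone benzoin reactions are established, so the reaction type is at least as well founded as the chosen annulation. Conjugate addition of the acyl anion to C7 would need a four-membered ring and should not compete.
- Against it here: the difficulty moves into A5, an eight-membered ring with four contiguous stereocentres (C1, C9, C5, C6) and a cis enone, whose preparation would take far more steps than the three short branches of the chosen plan. The formyl-bearing C5 is flanked by two β-silyloxy carbons, so the basic carbene conditions invite β-elimination and epimerisation. The transannular reach depends on a conformation that cannot be enforced, and the tert-butyl carbamate would call for acid beside the epoxide.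
- Comparison: better after the key step, equal in mechanistic soundness, worse before it, and very probably worse in total step count.

**Alternative 3:** The cuts are C1–C2 and C3–O.
- Forward key step: the aldehyde A7 (ring B only, with exocyclic methylene C2 on C3, acetate on C4, silyl ethers on C6 and C9, C7=C8, and aldehyde carbon C1 on C9) would be condensed with the complete chain amide A8 in HCO2H or with BF3·OEt2. The N-acyliminium ion would be attacked by C2, closing ring A, and the C3 cation captured by oxygen to give A6.
- In its favour: the chain enters intact, so no nitrogen protecting group and no late acylation are needed, which is better convergence than the chosen plan. C4 stays an acetate, so no retro-aldol-prone ketol is carried along, again a point on which it is better. Two bonds and ring A form in one operation, equal to the chosen key step.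
- Against it here: C4 is at the wrong oxidation level, so deacetylation, oxidation, epoxidation and desilylation follow and the post-key count is no lower. As ring A closes, the C3 cation becomes a bridgehead cation whose empty orbital is orthogonal to the C7=C8 π bond and which is destabilised by the C4 acetoxy group unless that group participates; its fate is hard to foresee. The acid can protonate the C2=C3–C8=C7 diene, ionise the allylic C6 silyl ether and condense the amide with the chain ketone. A7 needs four stereocentres (C4, C5, C6, C9) set beforehand, against none in the precursors of the chosen plan.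
- Comparison: on structure more convergent, on mechanism more speculative, on step economy longer because of the precursor.

Key step: step 7

## Steps

Step 1
Reactants: 1 cyclohexane-1,3-dione
Product: 2 2-diazocyclohexane-1,3-dione
Conditions: 4-AcNHC6H4SO2N3, Et3N, MeCN, 0 °C → rt
Reagents that add atoms: 4-acetamidobenzenesulfonyl azide, CC(=O)Nc1ccc(cc1)S(=O)(=O)N=[N+]=[N-]
Why: Regitz diazo transfer; the ammonium enolate of the 1,3-dione attacks the terminal azide nitrogen and the triazene collapses to the diazo dione and the sulfonamide, and cyclic 1,3-diones are standard substrates.

Step 2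
Reactants: 2 2-diazocyclohexane-1,3-dione; 3 benzyl alcohol
Product: 4 2-(benzyloxy)cyclohexane-1,3-dione (enolised in solution)
Conditions: Rh2(OAc)4 (1 mol%), BnOH (5 equiv), ClCH2CH2Cl, 80 °C
Reagents that add atoms: none
Why: Dirhodium carbenoid O–H insertion; the acceptor/acceptor carbenoid from 2 is trapped by the alcohol oxygen (oxonium ylide, then proton shift), and the excess of 3 lets insertion outrun Wolff ring contraction and insertion into the enol O–H of the product.

Step 3
Reactants: 5 benzyl (2-hydroxyethyl)carbamate
Product: 6 benzyl (2-oxoethyl)carbamate
Conditions: TEMPO (10 mol%), PhI(OAc)2 (1.1 equiv), CH2Cl2, rt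
Reagents that add atoms: none
Why: Nitroxyl (oxoammonium) oxidation of a primary alcohol stops at the aldehyde and leaves the carbamate untouched; 6 is not stored.

Step 4
Reactants: 6 benzyl (2-oxoethyl)carbamate
Product: 7 benzyl (3-oxoprop-1-en-2-yl)carbamate
Conditions: aq. HCHO (37%, 1.1 equiv), pyrrolidine (10 mol%), EtCO2H (10 mol%), i-PrOH, 45 °C; kept cold in solution and used the same day
Reagents that add atoms: formaldehyde, C=O
Why: Amine-catalysed Mannich condensation (α-methylenation of an aldehyde); the pyrrolidine enamine of 6 adds to the formaldehyde-derived iminium ion and the β-amino aldehyde loses pyrrolidine, while the carbamate keeps the nitrogen lone pair delocalised so that the enamide tautomer should persist.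

Step 5
Reactants: 8 hex-5-enoyl chloride; 9 pentylmagnesium bromide
Product: 10 undec-1-en-6-one
Conditions: Fe(acac)3 (3 mol%), THF, −78 °C
Reagents that add atoms: none
Why: Iron-catalysed acylation of a Grignard reagent; the low-valent ferrate couples with the acid chloride much faster than the Grignard reagent adds to the ketone formed, so mono-addition is expected and the terminal alkene is inert.

Step 6
Reactants: 10 undec-1-en-6-one; 11 acrylic acid
Product: 12 (E)-7-oxododec-2-enoic acid
Conditions: second-generation Grubbs catalyst (H2IMes)(PCy3)Cl2Ru=CHPh (3 mol%), CH2Cl2, 40 °C
Reagents that add atoms: none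
Why: Olefin cross-metathesis between a terminal alkene and an electron-poor acrylic partner that homodimerises slowly; the conjugated E isomer is the thermodynamic product and the ketone is inert to the ruthenium carbene.

Step 7
Reactants: 4 2-(benzyloxy)cyclohexane-1,3-dione; 7 benzyl (3-oxoprop-1-en-2-yl)carbamate
Product: 14 Cbz ketol (core with exo NHCbz on C1; OBn on C3; ketones at C4 and C8; C9–OH cis to N and syn to C4=O; 1S,3S,5R,9R), via open-chain Michael adduct 13 (not isolated)
Conditions: 1-[3,5-bis(trifluoromethyl)phenyl]-3-(6'-methoxycinchonan-9-yl)thiourea (10 mol%; 9-epi-quinine or 9-epi-quinidine series, using the pseudoenantiomer that gives 14), CH2Cl2, −20 °C → rt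
Reagents that add atoms: none
Why: Proposed new method: the quinuclidine nitrogen deprotonates the enol of 4 and the thiourea binds the carbonyl of 7, so C3 adds to the methylene terminus (bond C2–C3) and protonation of the amido enol gives the open aldehyde 13, in which C3 is quaternary but still prochiral. The same ammonium/thiourea pair then removes a C5 proton beside one of the two carbonyl groups and the enolate adds to the thiourea-bound aldehyde (bond C5–C9). The closest known reaction type is the amine-base Michael addition/intramolecular aldol of 2-alkylcyclohexane-1,3-diones with propenal to bicyclo[3.3.1]nonane ketols, together with tertiary amine–thiourea catalysis of 1,3-dicarbonyl conjugate additions; neither a 2-amido acceptor nor catalyst control over the carbonyl arm has been shown in this setting. Ring A, the only ring closed, forms in the 6-(enolendo)-exo-trig mode, because the enolate bond C4=C5 lies inside the new ring and the aldehyde C=O outside it. C3 and C5 are controlled together by the catalyst's choice of carbonyl arm, since the one-carbon bridge can only span them cis, and this choice alone fixes the absolute configuration. C1 is epimerisable in 13 through the aldehyde enol and should settle with nitrogen exo (equatorial on ring A), because the endo position collides with C7 across the cage. C9 is set by a chair-like closure in which the aldehyde oxygen lies syn to the enolate oxygen, which gives the axial hydroxyl hydrogen-bonded to the C4 carbonyl, and reversibility of the aldol lets other isomers drain into it. The step needs C- rather than O-alkylation at C3 (favoured by the soft conjugate acceptor), aldol without dehydration (secured because C5 becomes a bridgehead that cannot carry a C5=C9 or C4=C5 double bond) and carbonyl-arm selection, which nothing in the symmetric substrate secures and which rests on the catalyst alone.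

Step 8
Reactants: 14 Cbz ketol
Product: 15 bis(triethylsilyl) compound (C9–OSiEt3; C7=C8 silyl enol ether with OSiEt3 on C8; otherwise as 14; 1S,3S,5R,9R)
Conditions: Et3SiOTf (3 equiv), Et3N (5 equiv), CH2Cl2, −78 → 0 °C
Reagents that add atoms: triethylsilyl trifluoromethanesulfonate, CC[Si](CC)(CC)OS(=O)(=O)C(F)(F)F
Why: Silyl triflate with amine base silylates the C9 hydroxyl and, by soft enolisation, converts the C8 ketone into its C7=C8 silyl enol ether; C4 cannot enolise (quaternary C3, bridgehead C5), and a benzyl carbamate, unlike a tert-butyl carbamate, is not cleaved by silyl triflates. Capping the C9 hydroxyl closes the retro-aldol path for the basic steps that follow.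

Step 9
Reactants: 15 bis(triethylsilyl) compound
Product: 16 enone (C6=C7 conjugated with the C8 ketone; C9–OSiEt3; 1S,3S,5R,9R)
Conditions: Pd(OAc)2 (1.1 equiv), MeCN, rt → 40 °C
Reagents that add atoms: none
Why: Saegusa–Ito oxidation; divalent palladium adds to C7 of the silyl enol ether from the exo face and syn β-hydride elimination of the exo hydrogen on C6 gives the enone and zerovalent palladium, with no other regiochemistry available and the C9 silyl ether untouched.

Step 10
Reactants: 16 enone
Product: 17 epoxy ketone (C6–C7 epoxide on the exo face of ring B; C8 ketone; 1S,3R,5R,6S,7S,9R)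
Conditions: t-BuOOH (decane solution, 2 equiv), DBU (1.2 equiv), CH2Cl2, 0 °C
Reagents that add atoms: tert-butyl hydroperoxide, CC(C)(C)OO
Why: Weitz–Scheffer nucleophilic epoxidation; the tert-butylperoxy anion adds to C6 from the convex exo face (the endo face is covered by C1 and C2 of ring A) and the C7 enolate displaces tert-butoxide on the same face, which sets C6 and C7. The anhydrous hindered peroxide and the amidine base are chosen to spare the non-enolisable 1,3-diketone.

Step 11
Reactants: 17 epoxy ketone
Product: 19 allylic alcohol (exo C6–OH; C7=C8; C3–OBn; C4 ketone; C9–OSiEt3; 1S,3S,5R,6R,9R), via epoxy hydrazone 18 (not isolated)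
Conditions: N2H4·H2O (3 equiv), AcOH (1 equiv), MeOH, 0 °C → rt
Reagents that add atoms: none
Why: Wharton transposition; hydrazine condenses with the C8 carbonyl (C4 is screened by the C9 silyloxy group on one face and the epoxide on the other), the hydrazone opens the epoxide to an alkenyl diazene and loss of N2 leaves C7=C8 with hydrogen on C8. The C6–O bond is never broken, so the exo C6 hydroxyl keeps the configuration set in step 10.

Step 12
Reactants: 19 allylic alcohol
Product: 20 epoxy alcohol (C7–C8 epoxide on the exo face, cis to C6–OH; 1S,3S,5R,6S,7S,8S,9R)
Conditions: VO(acac)2 (5 mol%), t-BuOOH (1.5 equiv), CH2Cl2, 0 °C → rt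
Reagents that add atoms: tert-butyl hydroperoxide, CC(C)(C)OO
Why: Hydroxyl-directed epoxidation of a cyclic allylic alcohol; the vanadate ester of the pseudoaxial C6 hydroxyl delivers oxygen to C7=C8 on its own (exo) face, which is also the sterically open one, and this sets C7 and C8.

Step 13
Reactants: 20 epoxy alcohol
Product: 21 amino diol (free C1–NH2 and C3–OH; C6–OH; C7–C8 epoxide; C4 ketone; C9–OSiEt3; 1S,3S,5R,6S,7S,8S,9R)
Conditions: H2 (1 atm), Pd(OH)2/C, EtOH–EtOAc, rt
Reagents that add atoms: none
Why: Heterogeneous hydrogenolysis cleaves the benzyl carbamate (with loss of CO2) and the benzylic C–O bond of the C3 ether in one neutral operation; the epoxide is neither allylic nor benzylic, and the ketone and silyl ether are inert. The crude amine is used directly.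

Step 14
Reactants: 21 amino diol; 12 (E)-7-oxododec-2-enoic acid
Product: 22 N-acyl silyl ether (C9-triethylsilyl ether of the target; 1S,3S,5R,6S,7S,8S,9R)
Conditions: EDC·HCl (1.2 equiv), HOBt (1.2 equiv), CH2Cl2–DMF, 0 °C → rt
Reagents that add atoms: none
Why: Carbodiimide/hydroxybenzotriazole amide coupling; the primary amine attacks the active ester far faster than the hindered secondary C6 hydroxyl or the tertiary C3 hydroxyl, and conjugate addition of the amine to the acrylic double bond should not compete at 0 °C.

Step 15
Reactants: 22 N-acyl silyl ether
Product: 23 target (1S,3S,5S,6S,7S,8S,9R; (E)-7-oxododec-2-enamide on C1)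
Conditions: HF·pyridine, pyridine, THF, 0 °C → rt
Reagents that add atoms: none
Why: Fluoride-assisted cleavage of the triethylsilyl ether under pyridine-buffered, weakly acidic conditions that should not open the epoxide and, not being basic, do not start retro-aldol cleavage of the freed C9 ketol.

## Compound list

1 | cyclohexane-1,3-dione | O=C1CCCC(=O)C1 | starting material
2 | 2-diazocyclohexane-1,3-dione | O=C1CCCC(=O)C1=[N+]=[N-] | intermediate
3 | benzyl alcohol | OCc1ccccc1 | starting material
4 | 2-(benzyloxy)cyclohexane-1,3-dione | O=C1CCCC(=O)C1OCc1ccccc1 | intermediate
5 | benzyl (2-hydroxyethyl)carbamate | OCCNC(=O)OCc1ccccc1 | starting material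
6 | benzyl (2-oxoethyl)carbamate | O=CCNC(=O)OCc1ccccc1 | intermediate
7 | benzyl (3-oxoprop-1-en-2-yl)carbamate | C=C(NC(=O)OCc1ccccc1)C=O | intermediate
8 | hex-5-enoyl chloride | C=CCCCC(=O)Cl | starting material
9 | pentylmagnesium bromide | CCCCC[Mg]Br | starting material
10 | undec-1-en-6-one | C=CCCCC(=O)CCCCC | intermediate
11 | acrylic acid | C=CC(=O)O | starting material
12 | (E)-7-oxododec-2-enoic acid | CCCCCC(=O)CCC/C=C/C(=O)O | intermediate
13 | open-chain Michael adduct, benzyl {(2S)-3-[1-(benzyloxy)-2,6-dioxocyclohexyl]-1-oxopropan-2-yl}carbamate | O=C[C@@H](NC(=O)OCc1ccccc1)CC1(OCc2ccccc2)C(=O)CCCC1=O | intermediate (not isolated)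
14 | Cbz ketol (exo NHCbz on C1; OBn on C3; C4 and C8 ketones; C9–OH cis to N and syn to C4=O; 1S,3S,5R,9R) | O=C(OCc1ccccc1)N[C@H]1C[C@@]2(OCc3ccccc3)C(=O)[C@H](CCC2=O)[C@H]1O | intermediate
15 | bis(triethylsilyl) compound (C9–OSiEt3; C7=C8 silyl enol ether; 1S,3S,5R,9R) | O=C(OCc1ccccc1)N[C@H]1C[C@@]2(OCc3ccccc3)C(=O)[C@H](CC=C2O[Si](CC)(CC)CC)[C@H]1O[Si](CC)(CC)CC | intermediate
16 | enone (C6=C7–C8=O; C9–OSiEt3; 1S,3S,5R,9R) | O=C(OCc1ccccc1)N[C@H]1C[C@@]2(OCc3ccccc3)C(=O)[C@H](C=CC2=O)[C@H]1O[Si](CC)(CC)CC | intermediate
17 | epoxy ketone (exo C6–C7 epoxide; C8 ketone; 1S,3R,5R,6S,7S,9R) | O=C(OCc1ccccc1)N[C@H]1C[C@@]2(OCc3ccccc3)C(=O)[C@H]([C@@H]4O[C@@H]4C2=O)[C@H]1O[Si](CC)(CC)CC | intermediate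
18 | epoxy hydrazone (C8=N–NH2 derivative of 17; 1S,3S,5R,6S,7R,9R) | O=C(OCc1ccccc1)N[C@H]1C[C@@]2(OCc3ccccc3)C(=O)[C@H]([C@@H]4O[C@@H]4C2=NN)[C@H]1O[Si](CC)(CC)CC | intermediate (not isolated)
19 | allylic alcohol (exo C6–OH; C7=C8; 1S,3S,5R,6R,9R) | O=C(OCc1ccccc1)N[C@H]1C[C@@]2(OCc3ccccc3)C(=O)[C@H]([C@H](O)C=C2)[C@H]1O[Si](CC)(CC)CC | intermediate
20 | epoxy alcohol (exo C7–C8 epoxide cis to C6–OH; 1S,3S,5R,6S,7S,8S,9R) | O=C(OCc1ccccc1)N[C@H]1C[C@@]2(OCc3ccccc3)C(=O)[C@H]([C@H](O)[C@@H]4O[C@@H]42)[C@H]1O[Si](CC)(CC)CC | intermediate
21 | amino diol (C1–NH2; C3–OH; C6–OH; epoxide; C9–OSiEt3; 1S,3S,5R,6S,7S,8S,9R) | N[C@H]1C[C@@]2(O)C(=O)[C@H]([C@H](O)[C@@H]3O[C@@H]32)[C@H]1O[Si](CC)(CC)CC | intermediate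
22 | N-acyl silyl ether (C9-triethylsilyl ether of the target; 1S,3S,5R,6S,7S,8S,9R) | CCCCCC(=O)CCC/C=C/C(=O)N[C@H]1C[C@@]2(O)C(=O)[C@H]([C@H](O)[C@@H]3O[C@@H]32)[C@H]1O[Si](CC)(CC)CC | intermediate
23 | target (1S,3S,5S,6S,7S,8S,9R) | CCCCCC(=O)CCC/C=C/C(=O)N[C@H]1C[C@@]2(O)C(=O)[C@H]([C@H](O)[C@@H]3O[C@@H]32)[C@H]1O | target

## Step count and least certain steps

Total: 15 steps. Longest linear sequence: 11 steps (steps 1, 2 and 7 to 15, from 1).

**Step 7 (key step, new method).** The most likely failure is poor discrimination between the two carbonyl arms during ring closure. The plain amine-base closure is racemic, and the arms differ only through the remote and still mobile C1 centre. Slow equilibration at C9 and oligomerisation of 7 are secondary concerns. Fallback (known chemistry), setting out from 4 and 7 and returning at 14: the two are combined with the achiral base DABCO in MeCN at rt, the established base-mediated Michael–aldol annulation of 2-substituted cyclohexane-1,3-diones with propenals. This should give racemic material, that is 14 together with its mirror image, ent-ketol F1. The enantiomers are separated by preparative chromatography on a cellulose tris(3,5-dimethylphenylcarbamate) phase, F1 is set aside and the route continues from 14.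

**Step 10.** The most likely failure is nucleophilic cleavage of the non-enolisable 1,3-dicarbonyl array (retro-Claisen-type ring opening after peroxide addition to C8 or C4) in competition with conjugate addition. The fallback leaves the route at 14 and returns at 19, bypassing 15 to 18 and any peroxide anion. 14 is silylated at C9 (Et3SiCl, imidazole, DMF) to silyl ether F2. KN(SiMe3)2 (2.2 equiv) and PhNTf2 in THF at −78 °C give the C7=C8 enol triflate F3. Pd(OAc)2, PPh3, HCO2H and Bu3N in DMF at 60 °C reduce it to the alkene F4. Allylic oxidation with catalytic SeO2 and t-BuOOH in CH2Cl2 should then give 19, since C6 holds the only allylic hydrogens and the ene reaction/[2,3] shift takes place on the exo face.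

**Step 11.** The most likely failure is diversion of the hydrazone or the alkenyl diazene (condensation at C4 as well, ring closure across the 1,3-dicarbonyl unit, or solvolytic and radical decomposition of the diazene), so that little allylic alcohol forms. The fallback runs from 17 to 19. NaBH4 with CeCl3·7H2O in MeOH at −40 °C reduces the C8 carbonyl to epoxy alcohol F5; either C8 epimer serves. 1,1'-Thiocarbonyldiimidazole with DMAP in ClCH2CH2Cl at 60 °C gives thiocarbonylimidazolide F6. Bu3SnH and AIBN in toluene at 80 °C generate the C8 radical, which opens the neighbouring epoxide to the C7=C8 alkene and a C6 alkoxyl radical that is reduced to 19 (radical deoxygenative epoxide fragmentation of the Barton–McCombie type), again without breaking the C6–O bond.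

**Step 13.** The most likely failure is stalling of the O-debenzylation at the hindered tertiary ether once the liberated amine binds to the catalyst, so that forcing conditions and reductive opening of the epoxide come into play. The fallback runs from 20 to 22. Brief hydrogenolysis over Pd/C in EtOAc containing pyridine removes only the benzyl carbamate and gives amino benzyl ether F7. Coupling with 12 as in step 14 gives amide F8. The benzyl ether is then removed oxidatively with DDQ under visible-light irradiation in wet CH2Cl2, conditions that should leave the acrylamide, epoxide and silyl ether alone, to give 22.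

## Further compounds

F1 | step 7 | ent-ketol, mirror image of 14 (1R,3R,5S,9S) | O=C(OCc1ccccc1)N[C@@H]1C[C@]2(OCc3ccccc3)C(=O)[C@@H](CCC2=O)[C@@H]1O
F2 | step 10 | silyl ether, C9-triethylsilyl ether of 14 | O=C(OCc1ccccc1)N[C@H]1C[C@@]2(OCc3ccccc3)C(=O)[C@H](CCC2=O)[C@H]1O[Si](CC)(CC)CC
F3 | step 10 | enol triflate, C7=C8 with OSO2CF3 on C8 | O=C(OCc1ccccc1)N[C@H]1C[C@@]2(OCc3ccccc3)C(=O)[C@H](CC=C2OS(=O)(=O)C(F)(F)F)[C@H]1O[Si](CC)(CC)CC
F4 | step 10 | alkene, C7=C8 with C6 methylene | O=C(OCc1ccccc1)N[C@H]1C[C@@]2(OCc3ccccc3)C(=O)[C@H](CC=C2)[C@H]1O[Si](CC)(CC)CC
F5 | step 11 | epoxy alcohol, C8 carbinol of 17 (hydride from the exo face drawn) | O=C(OCc1ccccc1)N[C@H]1C[C@@]2(OCc3ccccc3)C(=O)[C@H]([C@@H]4O[C@@H]4[C@H]2O)[C@H]1O[Si](CC)(CC)CC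
F6 | step 11 | thiocarbonylimidazolide, C8 O-(imidazol-1-ylcarbonothioyl) derivative of F5 | O=C(OCc1ccccc1)N[C@H]1C[C@@]2(OCc3ccccc3)C(=O)[C@H]([C@@H]4O[C@@H]4[C@H]2OC(=S)n5ccnc5)[C@H]1O[Si](CC)(CC)CC
F7 | step 13 | amino benzyl ether, C1–NH2 with C3–OBn retained | N[C@H]1C[C@@]2(OCc3ccccc3)C(=O)[C@H]([C@H](O)[C@@H]4O[C@@H]42)[C@H]1O[Si](CC)(CC)CC
F8 | step 13 | amide, N-[(E)-7-oxododec-2-enoyl] derivative of F7 | CCCCCC(=O)CCC/C=C/C(=O)N[C@H]1C[C@@]2(OCc3ccccc3)C(=O)[C@H]([C@H](O)[C@@H]4O[C@@H]42)[C@H]1O[Si](CC)(CC)CC
A1 | alternative 1 | C1,C9 cis-fused oxazolidinone | O=C4N[C@H]1C[C@@]2(O[Si](C)(C)C(C)(C)C)C(=O)[C@H]([C@H](O[Si](C)(C)C(C)(C)C)[C@@H]3O[C@@H]32)[C@H]1O4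
A2 | alternative 1 | C9 primary carbamate with C1 methylene | C1C[C@@]2(O[Si](C)(C)C(C)(C)C)C(=O)[C@H]([C@H](O[Si](C)(C)C(C)(C)C)[C@@H]3O[C@@H]32)[C@H]1OC(N)=O
A3 | alternative 1 | propenal | C=CC=O
A4 | alternative 2 | bicyclo[3.3.1]nonenone bridgehead ketol | CC(C)(C)OC(=O)N[C@H]1C[C@@]2(O)C(=O)[C@H]([C@H](O[Si](C)(C)C(C)(C)C)C=C2)[C@H]1O[Si](C)(C)C(C)(C)C
A5 | alternative 2 | (Z)-cyclooctenone carrying the formyl group on C5 | CC(C)(C)OC(=O)N[C@H]1CC(=O)/C=C\[C@@H](O[Si](C)(C)C(C)(C)C)[C@@H](C=O)[C@H]1O[Si](C)(C)C(C)(C)C
A6 | alternative 3 | bicyclic amide with C3 hydroxyl, C4 acetate and C7=C8 | CCCCCC(=O)CCC/C=C/C(=O)N[C@H]1C[C@@]2(O)[C@H](OC(C)=O)[C@H]([C@H](O[Si](C)(C)C(C)(C)C)C=C2)[C@H]1O[Si](C)(C)C(C)(C)C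
A7 | alternative 3 | ring-B dienyl aldehyde with exocyclic methylene on C3 | C=C1[C@H](OC(C)=O)[C@H]([C@H](O[Si](C)(C)C(C)(C)C)C=C1)[C@@H](O[Si](C)(C)C(C)(C)C)C=O
A8 | alternative 3 | (E)-7-oxododec-2-enamide | CCCCCC(=O)CCC/C=C/C(N)=O
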